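(The readings are calculated for an exercise; the scatter is artificial.)

The product takes one reagent each, as the equivalents imply, so what stands at the stop is capped by the reagent fed by then.

| flask | solid substrate | reagent | remark | time |
|---|---|---|---|---|
| Friday's | 0.025 M | 1.2 equiv (fed, over 1.0 h) | run made earlier |  |
| Tuesday's | 0.038 M | 1.2 equiv (fed, over 1.0 h) | run made earlier |  |
| larch | 0.050 M | 1.20 equiv (fed, over 1.0 h) |  | 1.0 h |
| cedar | 0.050 M | 1.20 equiv (fed, over 2.0 h) |  | 1.0 h |
| birch | 0.050 M | 1.20 equiv (fed, over 4.0 h) |  | 1.0 h |

| run | time / min | product / % | solid substrate / % |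
|---|---|---|---|
| Friday's | 12.0 | 8.5 | 68.7 |
| Friday's | 25.0 | 34.0 | 37.5 |
| Friday's | 40.0 | 65.6 | 4.6 |
| Friday's | 50.0 | 81.3 | 0 |
| Friday's | 60.0 | 90.9 | 0 |
| Tuesday's | 12.0 | 8.9 | 73.9 |
| Tuesday's | 25.0 | 27.3 | 53.9 |
| Tuesday's | 40.0 | 51.6 | 28.1 |
| Tuesday's | 50.0 | 70.4 | 11.8 |
| Tuesday's | 60.0 | 86.9 | 0.4 |

(standard deviation of a reading: 1 percentage point)

- solid substrate is a solid; its amount is given per volume of the solution
- at the start none of the solid substrate is in solution
- percentages count the whole charge, also what has not yet gone in
- "hardly changes" means that all values lie within two and a half points (for a concentration: within two and a half percent of the largest)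

1. amount of product at the end, in percent of the solid substrate charged for larch, cedar, birch, in this order
2. the shape of the row from first to last (rises all the way / falls, then rises / rises, then falls / falls all the way / hardly changes)

1. My number is the delivered ratio: equivalents times running time over dosing time, for a stop that comes no later than the end of the feed; it is the reagent fed by the stop per solid substrate charged. For larch it is 120%.
2. For cedar it is 60.0% and for birch 30.0%. Both are less than the charge, so in cedar and birch the fed reagent is the limiting reagent and the ratio is the ceiling on product. Larch's ceiling is the charge, 100%.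
3. One number is not enough. Friday's and Tuesday's runs both reach 120% at 60.0 min, yet they give 90.9% and 86.9%. Over its last 20.0 min, Tuesday's run makes product at 6.71 × 10⁻⁴ M min⁻¹, slower than its feed of 7.60 × 10⁻⁴ M min⁻¹. Larch is fed faster than Tuesday's run, at 0.00100 M min⁻¹.
4. My own reckoning: Tuesday's hour gave 0.0330 M, which is 66.0% of larch's charge. Friday's feed of 5.00 × 10⁻⁴ M min⁻¹ matches cedar's, and its hour's product is 45.5% of cedar's charge. I put birch just under its ceiling.
5. The forecast gives 72%, 53% and 28%, above mine for larch and cedar, and says “Every run stops at 1.0 h, so slower feeds deliver less reagent”. Its shape is falls all the way, and so is mine.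
6. The flasks give 71.3%, 52.1% and 28.1%: falls all the way.

    solid substrate ⇌ dissolved substrate, rate k1*(cs1 - [dissolved substrate]) while solid is left; crystals form when [dissolved substrate] > cs1 (solubility = 28.0 mM, k = 0.0240 min⁻¹)
    2 solid substrate → homo dimer (k = 0.0810 M⁻¹ min⁻¹)
    dissolved substrate + reagent → product (k = 20.0 M⁻¹ min⁻¹)

In larch, the midpoint of the dissolving up to the stop falls at 0.511 h and that of the conversion to product at 0.552 h, while reagent rises from 23.8% of its charge at 0.500 h to 40.6% at 1.00 h, and product stands at 59.4% of the delivered ratio. In birch, dissolved substrate stands at 19.4% of the solid substrate charged at 0.500 h and 26.8% at 1.00 h, while reagent stands at 2.41% of its charge at 0.500 h and 1.60% at 1.00 h, and product stands at 93.7% of the delivered ratio of 30.0%.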